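**Strategy.** The route rests on disconnecting the ketone between its carbonyl carbon and the adjacent CH2 of the propanone chain. That carbonyl sits on C7 of the benzene ring of the 2,5-dihydro-1-benzoxepine, flanked by the phenolic hydroxyls on C6 and C8, so the ketone is the formal adduct of a salicylaldehyde C–H bond across a vinylarene. A rhodium-catalysed, phenoxide-chelated anti-Markovnikov hydroacylation therefore joins the benzoxepine-7-carbaldehyde (free C6/C8 hydroxyls) to 3,4-bis(silyloxy)styrene in one atom-economical operation, with no protection of the acyl-bearing ring. The aldehyde comes from phloroglucinaldehyde by Claisen rearrangement and ring-closing metathesis.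

Key step: step 7

Remark on the chemistry: the target has no stereocentre, and the C3=C4 double bond lies inside the seven-membered ring and is necessarily cis, so no stereodescriptor is needed. 2,4,6-Trihydroxybenzaldehyde, 3,4-dihydroxybenzaldehyde, allyl bromide and 3-bromo-2-methylprop-1-ene are taken as commercial.

**Step 1**
Reactants: 1 2,4,6-trihydroxybenzaldehyde
Product: 2 4-(allyloxy)-2,6-dihydroxybenzaldehyde
Conditions: allyl bromide (1.0 equiv), KHCO3 (1.1 equiv), DMF, 25–40 °C
Reagents that add atoms: allyl bromide, C=CCBr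
Why: Williamson etherification; bicarbonate should ionise only the 4-OH (para to the formyl group, a vinylogous acid, not hydrogen-bonded), while the 2- and 6-OH are held by the carbonyl, so one equivalent of electrophile should give mainly the para mono-ether.

**Step 2**
Reactants: 2 4-(allyloxy)-2,6-dihydroxybenzaldehyde
Product: 3 3-allyl-2,4,6-trihydroxybenzaldehyde
Conditions: PhNEt2, 180 °C, sealed tube, Ar
Reagents that add atoms: none
Why: aromatic Claisen rearrangement ([3,3]-sigmatropic shift, then tautomerisation); the two ortho positions C3 and C5 are equivalent by symmetry, so a single C-allyl product is expected, and the basic solvent suppresses acid-catalysed cyclisation onto the new allyl group.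

**Step 3**
Reactants: 3 3-allyl-2,4,6-trihydroxybenzaldehyde
Product: 4 3-allyl-2,6-dihydroxy-4-[(2-methylprop-2-en-1-yl)oxy]benzaldehyde
Conditions: 3-bromo-2-methylprop-1-ene (1.05 equiv), KHCO3 (1.1 equiv), DMF, 25–40 °C
Reagents that add atoms: 3-bromo-2-methylprop-1-ene, C=C(C)CBr
Why: Williamson etherification with the same acidity-based selectivity as step 1; the para 4-OH is the most acidic and the only hydroxyl not engaged with the formyl group.

**Step 4**
Reactants: 4 3-allyl-2,6-dihydroxy-4-[(2-methylprop-2-en-1-yl)oxy]benzaldehyde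
Product: 5 6,8-dihydroxy-3-methyl-2,5-dihydro-1-benzoxepine-7-carbaldehyde
Conditions: Grubbs II (5 mol %), 1,4-benzoquinone (10 mol %), CH2Cl2 (0.005 M), 40 °C
Reagents that add atoms: none
Why: ring-closing metathesis between the monosubstituted C-allyl and the 1,1-disubstituted O-methallyl olefin should close the seven-membered ring with its trisubstituted (necessarily cis) alkene, driven by loss of ethylene; benzoquinone suppresses Ru–H double-bond migration.

**Step 5**
Reactants: 6 3,4-dihydroxybenzaldehyde
Product: 7 3,4-bis(tert-butyldimethylsilyloxy)benzaldehyde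
Conditions: TBSCl (2.4 equiv), imidazole (5 equiv), DMF, rt
Reagents that add atoms: tert-butyldimethylsilyl chloride, CC(C)(C)[Si](C)(C)Cl
Why: standard imidazole-promoted silylation of both catechol hydroxyls, which masks the chelating catechol for the rhodium step.

**Step 6**
Reactants: 7 3,4-bis(tert-butyldimethylsilyloxy)benzaldehyde
Product: 8 3,4-bis(tert-butyldimethylsilyloxy)styrene
Conditions: Ph3PCH3Br (1.3 equiv), n-BuLi (1.25 equiv), THF, 0 °C; then 7, 0 °C to rt
Reagents that add atoms: methyltriphenylphosphonium bromide, C[P+](c1ccccc1)(c1ccccc1)c1ccccc1.[Br-]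
Why: Wittig methylenation of an aromatic aldehyde with the preformed non-stabilised ylide; aryl silyl ethers should tolerate the base-free ylide solution.

**Step 7**
Reactants: 5 6,8-dihydroxy-3-methyl-2,5-dihydro-1-benzoxepine-7-carbaldehyde; 8 3,4-bis(tert-butyldimethylsilyloxy)styrene (1.5 equiv)
Product: 9 3-[3,4-bis(tert-butyldimethylsilyloxy)phenyl]-1-(6,8-dihydroxy-3-methyl-2,5-dihydro-1-benzoxepin-7-yl)propan-1-one
Conditions: [Rh(cod)Cl]2 (2.5 mol %), BINOL-derived N,N-bis(1-phenylethyl)phosphoramidite (10 mol %), K3PO4 (10 mol %), BHT (cat.), 1,2-dichloroethane, 70 °C, Ar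
Reagents that add atoms: none
Why: The phenoxide of the C6 or C8 hydroxyl binds Rh(I) and delivers the formyl C–H bond to the metal, giving a five-membered O,C-chelated acyl–Rh(III) hydride that resists decarbonylation; the vinyl group of 8 inserts into Rh–H, and C–C reductive elimination from the acyl–alkyl complex forms the carbonyl–CH2 bond. The closest known reaction type is the Rh/phosphoramidite/phosphate-catalysed, linear-selective intermolecular hydroacylation of terminal alkenes with salicylaldehydes that carry further free phenols. No ring is closed and no stereocentre is created. The step needs anti-Markovnikov regioselectivity (linear ketone, not the branched α-aryl ketone): hydride insertion is reversible, the bulky monodentate ligand should make reductive elimination from the primary alkyl faster than from the secondary benzylic rhodium species, and silylation of both catechol oxygens removes any hydroxyl that could chelate and steer the vinylarene to branched insertion. It also needs chemoselectivity for the monosubstituted vinyl group over the trisubstituted C3=C4 ring alkene, which the much slower coordination and insertion of the hindered internal olefin should secure. Either ortho hydroxyl can act as the chelating arm and both lead to the same product.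

**Step 8**
Reactants: 9 3-[3,4-bis(tert-butyldimethylsilyloxy)phenyl]-1-(6,8-dihydroxy-3-methyl-2,5-dihydro-1-benzoxepin-7-yl)propan-1-one
Product: 10 3-(3,4-dihydroxyphenyl)-1-(6,8-dihydroxy-3-methyl-2,5-dihydro-1-benzoxepin-7-yl)propan-1-one (CNP0203471.0)
Conditions: TBAF (2.2 equiv), AcOH (2.2 equiv), THF, 0 °C
Reagents that add atoms: none
Why: fluoride-mediated cleavage of the two aryl silyl ethers; acetic acid buffering keeps the polyphenol protonated and leaves the allyl aryl ether and ring alkene untouched.

**Compound list**
1 | 2,4,6-trihydroxybenzaldehyde | O=Cc1c(O)cc(O)cc1O | starting material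
2 | 4-(allyloxy)-2,6-dihydroxybenzaldehyde | C=CCOc1cc(O)c(C=O)c(O)c1 | intermediate
3 | 3-allyl-2,4,6-trihydroxybenzaldehyde | C=CCc1c(O)cc(O)c(C=O)c1O | intermediate
4 | 3-allyl-2,6-dihydroxy-4-[(2-methylprop-2-en-1-yl)oxy]benzaldehyde | C=CCc1c(OCC(C)=C)cc(O)c(C=O)c1O | intermediate
5 | 6,8-dihydroxy-3-methyl-2,5-dihydro-1-benzoxepine-7-carbaldehyde | CC1=CCc2c(cc(O)c(C=O)c2O)OC1 | intermediate
6 | 3,4-dihydroxybenzaldehyde | O=Cc1ccc(O)c(O)c1 | starting material
7 | 3,4-bis(tert-butyldimethylsilyloxy)benzaldehyde | CC(C)(C)[Si](C)(C)Oc1ccc(C=O)cc1O[Si](C)(C)C(C)(C)C | intermediate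
8 | 3,4-bis(tert-butyldimethylsilyloxy)styrene | C=Cc1ccc(O[Si](C)(C)C(C)(C)C)c(O[Si](C)(C)C(C)(C)C)c1 | intermediate
9 | 3-[3,4-bis(tert-butyldimethylsilyloxy)phenyl]-1-(6,8-dihydroxy-3-methyl-2,5-dihydro-1-benzoxepin-7-yl)propan-1-one | CC1=CCc2c(cc(O)c(C(=O)CCc3ccc(O[Si](C)(C)C(C)(C)C)c(O[Si](C)(C)C(C)(C)C)c3)c2O)OC1 | intermediate
10 | 3-(3,4-dihydroxyphenyl)-1-(6,8-dihydroxy-3-methyl-2,5-dihydro-1-benzoxepin-7-yl)propan-1-one | CC1=CCc2c(cc(O)c(C(=O)CCc3ccc(O)c(O)c3)c2O)OC1 | target

**Total step count:** 8
**Longest linear sequence:** 6 (steps 1, 2, 3, 4, 7, 8)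

**Steps most likely to fail**

Step 7 (key step). The vinylarene may insert in the Markovnikov sense and give the branched α-aryl ketone. Decarbonylation of the acyl rhodium species or Rh–H-mediated migration of the ring double bond may also erode the yield. The fallback forms the same carbonyl–CH2 bond by polar addition of a primary organolithium to the protected aldehyde; it sets out from 5 and 8 and comes back at 9.
- Aldehyde 5 would be protected (MOMCl, NaH, DMF, 0 °C) as 6,8-bis(methoxymethoxy)-3-methyl-2,5-dihydro-1-benzoxepine-7-carbaldehyde F1.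
- Styrene 8 would be hydroborated with 9-BBN (THF) to the anti-Markovnikov adduct B-{2-[3,4-bis(tert-butyldimethylsilyloxy)phenyl]ethyl}-9-borabicyclo[3.3.1]nonane F2 (not isolated). Oxidation (NaBO3·4H2O) would give 2-[3,4-bis(tert-butyldimethylsilyloxy)phenyl]ethan-1-ol F3, and I2, PPh3 and imidazole would convert it into 4-(2-iodoethyl)-1,2-bis(tert-butyldimethylsilyloxy)benzene F4.
- Iodine–lithium exchange (t-BuLi, Et2O, −78 °C) would give 2-[3,4-bis(tert-butyldimethylsilyloxy)phenyl]ethyllithium F5 (not isolated). Its addition to F1 should give the racemic carbinol 3-[3,4-bis(tert-butyldimethylsilyloxy)phenyl]-1-[6,8-bis(methoxymethoxy)-3-methyl-2,5-dihydro-1-benzoxepin-7-yl]propan-1-ol F6.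
- Dess–Martin oxidation would give 3-[3,4-bis(tert-butyldimethylsilyloxy)phenyl]-1-[6,8-bis(methoxymethoxy)-3-methyl-2,5-dihydro-1-benzoxepin-7-yl]propan-1-one F7. Chemoselective cleavage of the two MOM ethers (TMSOTf, 2,2′-bipyridyl, CH2Cl2, 0 °C; then H2O) would then return 9.

Step 2. At the temperature the sigmatropic shift needs, a free ortho hydroxyl may add to the newly formed allyl group (closure to a 2-methyl-2,3-dihydrobenzofuran), and the polyhydroxy aldehyde may decompose. The fallback avoids the thermal rearrangement: it sets out from 1 and comes back at 3 by direct C-allylation of the phloroglucinol-type phenoxide in water (allyl bromide, 1.0 equiv, 10% aq. KOH, 0 °C), where the ambident anion should react mainly through carbon. The mono-C-allyl compound would be separated from di-C-allyl and O-allyl material by chromatography. No new compound arises (F0).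

Step 1. Alkylation may run on to the second, non-chelated ortho hydroxyl, and the electron-rich ring may be C-allylated. The fallback replaces phenoxide alkylation by a redox condensation: it sets out from 1 and comes back at 2 by Mitsunobu etherification with allyl alcohol (PPh3, DIAD, THF, 0 °C to rt). Only the most acidic, non-hydrogen-bonded para hydroxyl should be engaged, and no phenoxide is generated that could attack through carbon. No new compound arises (F0).

**Further compounds**
F1 | step 7 | 6,8-bis(methoxymethoxy)-3-methyl-2,5-dihydro-1-benzoxepine-7-carbaldehyde | CC1=CCc2c(cc(OCOC)c(C=O)c2OCOC)OC1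
F2 | step 7 | B-{2-[3,4-bis(tert-butyldimethylsilyloxy)phenyl]ethyl}-9-borabicyclo[3.3.1]nonane (not isolated) | C1CCC2CCCC1B2CCc1ccc(O[Si](C)(C)C(C)(C)C)c(O[Si](C)(C)C(C)(C)C)c1
F3 | step 7 | 2-[3,4-bis(tert-butyldimethylsilyloxy)phenyl]ethan-1-ol | OCCc1ccc(O[Si](C)(C)C(C)(C)C)c(O[Si](C)(C)C(C)(C)C)c1
F4 | step 7 | 4-(2-iodoethyl)-1,2-bis(tert-butyldimethylsilyloxy)benzene | ICCc1ccc(O[Si](C)(C)C(C)(C)C)c(O[Si](C)(C)C(C)(C)C)c1
F5 | step 7 | 2-[3,4-bis(tert-butyldimethylsilyloxy)phenyl]ethyllithium (not isolated) | [Li]CCc1ccc(O[Si](C)(C)C(C)(C)C)c(O[Si](C)(C)C(C)(C)C)c1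
F6 | step 7 | 3-[3,4-bis(tert-butyldimethylsilyloxy)phenyl]-1-[6,8-bis(methoxymethoxy)-3-methyl-2,5-dihydro-1-benzoxepin-7-yl]propan-1-ol (racemic) | CC1=CCc2c(cc(OCOC)c(C(O)CCc3ccc(O[Si](C)(C)C(C)(C)C)c(O[Si](C)(C)C(C)(C)C)c3)c2OCOC)OC1
F7 | step 7 | 3-[3,4-bis(tert-butyldimethylsilyloxy)phenyl]-1-[6,8-bis(methoxymethoxy)-3-methyl-2,5-dihydro-1-benzoxepin-7-yl]propan-1-one | CC1=CCc2c(cc(OCOC)c(C(=O)CCc3ccc(O[Si](C)(C)C(C)(C)C)c(O[Si](C)(C)C(C)(C)C)c3)c2OCOC)OC1
F0 | step 2 | none | none
F0 | step 1 | none | none
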